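**Retrosynthetic overview**
1. Target 18 comes from 9α‑hydroxy ketone 15 by a late angelate esterification. The tiglate is carried from the ring B stage.
2. 15 comes from bridged methyl ketal 14, and 14 from bromoketal 12. One radical cascade closes the oxolane (C‑1–C‑10) and then ring A (C‑4–C‑5), setting C‑10, C‑5 and C‑4.
3. 12 comes from allylic alcohol 8 and (E)‑2‑methoxypenta‑1,3‑diene 11, which supplies C‑1 to C‑4 and C‑15.
4. Ring B and C‑7 come from (+)‑3‑carene by allylic oxidation and opening of the cyclopropane to the isopropenyl group. C‑8 and C‑9 follow by substrate control.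
5. Ring order: ring B from the chiral pool, then oxolane and ring A together, then the oxolane is opened.

Convention (assumed for all compounds): carbons carry the eremophilane numbers of the target. These are ketone C‑2, CHMe C‑4, quaternary C‑5, isopropenyl C‑7, tiglate C‑8, angelate C‑9 and ring‑fusion CH C‑10. β is the face of H‑10, both ring methyl groups and the isopropenyl group; α is the face of both acyloxy groups. Ring A is C‑1 to C‑5 plus C‑10, and ring B is C‑5 to C‑10.

Step 1
Reactants: 1 (+)-3-carene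
Product: 2 (1R,6S)-4,7,7-trimethylbicyclo[4.1.0]hept-3-en-2-one (car-3-en-5-one)
Conditions: CrO3, 3,5-dimethylpyrazole, CH2Cl2, −20 °C
Reagents that add atoms: chromium trioxide `O=[Cr](=O)=O`
Why: Allylic oxidation by the CrO3–dimethylpyrazole complex takes the ring CH2 next to the unsubstituted alkene carbon and gives the β‑methyl enone, while both cyclopropane stereocentres stay untouched.

Step 2
Reactants: 2 car-3-en-5-one
Product: 3 (5S)-3-methyl-5-(prop-1-en-2-yl)cyclohex-2-en-1-one
Conditions: PhMe (0.1 M), base-washed sealed tube, 230 °C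
Reagents that add atoms: none
Why: In this retro‑Conia‑ene reaction (homo‑1,5‑hydrogen shift) the endo methyl group is cis to the acyl carbon on the cyclopropane, so its hydrogen moves to the carbonyl oxygen as the C‑8–C‑11 bond breaks, and the dienol tautomerises to 3 with C‑7 kept as in carene.

Step 3
Reactants: 3 (5S)-3-methyl-5-(prop-1-en-2-yl)cyclohex-2-en-1-one, 4 tigloyl chloride
Product: 7 (1R,6R)-4-methyl-2-oxo-6-(prop-1-en-2-yl)cyclohex-3-en-1-yl (E)-2-methylbut-2-enoate, via lithium dienolate 5 (not isolated), via lithium 8-alkoxide 6 (not isolated)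
Conditions: LiN(SiMe3)2, THF, −78 °C; 3-phenyl-2-(phenylsulfonyl)oxaziridine, −78 °C; then 4, −78 to 0 °C
Reagents that add atoms: 3-phenyl-2-(phenylsulfonyl)oxaziridine `O=S(=O)(c1ccccc1)N1OC1c1ccccc1`; tigloyl chloride `C/C=C(\C)C(=O)Cl`
Why: Kinetic α′‑deprotonation and Davis enolate hydroxylation occur anti to the neighbouring isopropenyl group (8α‑oxygen, trans‑diequatorial, also the thermodynamic epimer), and the alkoxide is O‑acylated in the same flask.

Step 4
Reactants: 7 8α-tigloyloxy enone
Product: 8 (1R,2S,6R)-2-hydroxy-4-methyl-6-(prop-1-en-2-yl)cyclohex-3-en-1-yl (E)-2-methylbut-2-enoate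
Conditions: Li[HB(s-Bu)3], THF, −78 °C; AcOH quench at −78 °C
Reagents that add atoms: none
Why: The bulky borohydride reduces the β,β‑disubstituted enone 1,2 along the equatorial line from the β face, which gives the pseudoaxial 9α‑alcohol cis to the tiglate, and the cold acid quench prevents 1,2‑acyl shift.

Step 5
Reactants: 9 (E)-pent-3-en-2-one
Product: 11 (E)-2-methoxypenta-1,3-diene, via dimethyl ketal 10 (not isolated)
Conditions: HC(OMe)3, MeOH, TsOH (cat.), rt; then KHSO4 (cat.), 140 °C, distil
Reagents that add atoms: trimethyl orthoformate `COC(OC)OC`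
Why: Orthoformate ketalisation followed by acid‑catalysed loss of methanol toward the methyl group gives the cross‑conjugated enol ether with the (E)‑alkene unchanged.

Step 6
Reactants: 8 9α-allylic alcohol, 11 (E)-2-methoxypenta-1,3-diene
Product: 12 9α-O-[(2S,3E)-1-bromo-2-methoxypent-3-en-2-yl] ether of 8 (mixed bromoketal)
Conditions: NBS, 11 (3 equiv), CH2Cl2, −78 to −40 °C; ketal epimers separated on SiO2, unwanted epimer re-equilibrated with camphorsulfonic acid (cat.)
Reagents that add atoms: N-bromosuccinimide `O=C1CCC(=O)N1Br`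
Why: In this Ueno–Stork haloketalisation the electron‑rich enol ether is brominated at C‑1 far faster than any other alkene, the alcohol caps the oxocarbenium carbon C‑2, and the new ketal centre forms unselectively, so the (2S) epimer is selected by separation and recycling.

Step 7
Reactants: 12 mixed bromoketal
Product: 14 2α,9α-epoxy-2β-methoxy-8α-tigloyloxy-10βH-eremophil-11-ene (bridged tricyclic ketal), via tertiary C-5 radical 13 (not isolated)
Conditions: Bu3SnH (1.2 equiv) + AIBN (cat.) by syringe pump over 8 h, PhH (2 mM), 80 °C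
Reagents that add atoms: none
Why: Proposed new method: bromine abstraction gives the primary C‑1 radical, which hangs from the pseudoaxial 9α‑oxygen and closes 5‑exo on C‑10 from the α face (cis‑fused oxolane, H‑10 β), the tertiary radical 13 then has the endo propenyl group held under its α lobe and closes 6‑endo on C‑4 through a chair with the (E)‑methyl group equatorial (5β‑Me, 4β‑Me with H‑4 tucked into the concave face, cis‑decalin), and the C‑3 radical takes hydrogen from Bu3SnH; the closest known reaction types are the Ueno–Stork haloacetal cyclisation and the 6‑endo closures of tertiary radicals in radical polyene cyclisations.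

Step 8
Reactants: 14 bridged tricyclic ketal
Product: 15 9α-hydroxy-8α-tigloyloxy-10βH-eremophil-11-en-2-one
Conditions: PPTS (cat.), acetone/H2O 9:1, 40 °C
Reagents that add atoms: water `O`
Why: Mild ketal hydrolysis cleaves the ring C‑2–O bond with help from the methoxy oxygen, which frees the C‑2 ketone and the 9α‑hydroxyl without touching the tiglate, the isopropenyl group or any stereocentre.

Step 9
Reactants: 15 9α-hydroxy ketone, 16 angelic acid
Product: 18 8α-tigloyloxy-9α-angeloyloxy-10βH-eremophil-11-en-2-one (target), via mixed anhydride 17 (not isolated)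
Conditions: 2,4,6-Cl3C6H2COCl, Et3N, PhMe, rt; then 15, 80 °C (no DMAP)
Reagents that add atoms: angelic acid `C/C=C(/C)C(=O)O`
Why: Yamaguchi esterification without a nucleophilic catalyst acylates the hindered axial alcohol while keeping the (Z)‑geometry, and the free 9‑OH with 8‑tiglate arrangement is the stable regioisomer, so no acyl scrambling precedes it.

**Compound list**
1 | (+)-3-carene, (1S,6R)-3,7,7-trimethylbicyclo[4.1.0]hept-3-ene | `CC1=CC[C@@H]2[C@H](C1)C2(C)C` | starting material
2 | (1R,6S)-4,7,7-trimethylbicyclo[4.1.0]hept-3-en-2-one | `CC1=CC(=O)[C@@H]2[C@H](C1)C2(C)C` | intermediate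
3 | (5S)-3-methyl-5-(prop-1-en-2-yl)cyclohex-2-en-1-one | `C=C(C)[C@H]1CC(C)=CC(=O)C1` | intermediate
4 | tigloyl chloride, (E)-2-methylbut-2-enoyl chloride | `C/C=C(\C)C(=O)Cl` | starting material
5 | lithium cross-conjugated dienolate of 3 (C-8=C-9) | `C=C(C)[C@H]1CC(C)=CC([O-])=C1.[Li+]` | intermediate
6 | lithium (1R,6R)-4-methyl-2-oxo-6-(prop-1-en-2-yl)cyclohex-3-en-1-olate | `C=C(C)[C@H]1CC(C)=CC(=O)[C@@H]1[O-].[Li+]` | intermediate
7 | (1R,6R)-4-methyl-2-oxo-6-(prop-1-en-2-yl)cyclohex-3-en-1-yl (E)-2-methylbut-2-enoate | `C=C(C)[C@H]1CC(C)=CC(=O)[C@@H]1OC(=O)/C(C)=C/C` | intermediate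
8 | (1R,2S,6R)-2-hydroxy-4-methyl-6-(prop-1-en-2-yl)cyclohex-3-en-1-yl (E)-2-methylbut-2-enoate | `C=C(C)[C@H]1CC(C)=C[C@H](O)[C@@H]1OC(=O)/C(C)=C/C` | intermediate
9 | (E)-pent-3-en-2-one | `C/C=C/C(C)=O` | starting material
10 | (E)-4,4-dimethoxypent-2-ene | `COC(C)(OC)/C=C/C` | intermediate
11 | (E)-2-methoxypenta-1,3-diene | `C=C(OC)/C=C/C` | intermediate
12 | 9α-O-[(2S,3E)-1-bromo-2-methoxypent-3-en-2-yl] ether of 8 | `C=C(C)[C@H]1CC(C)=C[C@H](O[C@@](CBr)(OC)/C=C/C)[C@@H]1OC(=O)/C(C)=C/C` | intermediate
13 | cis-fused oxolane with tertiary radical at C-5 and endo (E)-propenyl group on C-2 | `C=C(C)[C@H]1C[C](C)[C@@H]2C[C@](OC)(/C=C/C)O[C@@H]2[C@@H]1OC(=O)/C(C)=C/C` | intermediate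
14 | 2α,9α-epoxy-2β-methoxy-8α-tigloyloxy-10βH-eremophil-11-ene | `C=C(C)[C@H]1C[C@@]2(C)[C@@H]3C[C@](OC)(C[C@@H]2C)O[C@@H]3[C@@H]1OC(=O)/C(C)=C/C` | intermediate
15 | 9α-hydroxy-8α-tigloyloxy-10βH-eremophil-11-en-2-one | `C=C(C)[C@H]1C[C@@]2(C)[C@H](CC(=O)C[C@@H]2C)[C@H](O)[C@@H]1OC(=O)/C(C)=C/C` | intermediate
16 | angelic acid, (Z)-2-methylbut-2-enoic acid | `C/C=C(/C)C(=O)O` | starting material
17 | angelic 2,4,6-trichlorobenzoic anhydride | `C/C=C(/C)C(=O)OC(=O)c1c(Cl)cc(Cl)cc1Cl` | intermediate
18 | 8α-tigloyloxy-9α-angeloyloxy-10βH-eremophil-11-en-2-one | `C=C(C)[C@H]1C[C@@]2(C)[C@H](CC(=O)C[C@@H]2C)[C@H](OC(=O)/C(C)=C\C)[C@@H]1OC(=O)/C(C)=C/C` | target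

**Total step count:** 9. **Longest linear sequence:** 8 (1 → 2 → 3 → 7 → 8 → 12 → 14 → 15 → 18).

**Steps most likely to fail**

Step 7 (radical bicyclisation). Radical 13 may be reduced before the unactivated propenyl group is reached. The fallback makes the acceptor electron‑poor and traceless. tert‑Butyl acetoacetate and acetaldehyde are condensed (piperidine/AcOH, Knoevenagel) to tert‑butyl (Z)‑2‑acetylbut‑2‑enoate F1. HC(OMe)3/TsOH and then Me3SiOTf/i‑Pr2NEt turn it into tert‑butyl (Z)‑2‑(1‑methoxyethenyl)but‑2‑enoate F2. Alcohol 8, F2 and NBS give the ester‑bearing bromoketal F3. Its tertiary radical closes ring A by a polarity‑matched Giese addition to the tricyclic ketal ester F4 (C‑3 epimers). TsOH·H2O in wet toluene at 80 °C then cleaves the ketal and the tert‑butyl ester and decarboxylates the β‑keto acid. This path sets out from 8 and comes back at 15.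

Step 2 (thermal cyclopropane opening). The temperature needed may lead to aromatisation or double‑bond migration. The fallback opens the cyclopropyl ketone ionically. Me3SiI in CH2Cl2 at −20 °C silylates the carbonyl oxygen and delivers iodide to the tertiary carbon C‑11, giving the iodo silyl dienol ether F5. The silyl group blocks re‑closure of the cyclopropane. DBU then eliminates HI toward a methyl group, and aqueous work‑up frees the enone. This path sets out from 2 and comes back at 3.

Step 9 (angelate on the hindered axial, partly hemiketalised 9α‑OH). Acylation may stall or give tiglate by Z/E isomerisation. The fallback builds the (Z)‑alkene on the ester. Compound 15 is coupled (DCC, DMAP cat.) with 2‑[bis(2,2,2‑trifluoroethoxy)phosphoryl]propanoic acid to the phosphonopropionate F6. KN(SiMe3)2/18‑crown‑6 and acetaldehyde at −78 °C (Still–Gennari olefination) then give the angelate directly. This path sets out from 15 and comes back at 18.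

**Further compounds**
F1 | step 7 | tert-butyl (Z)-2-acetylbut-2-enoate | `C/C=C(/C(C)=O)C(=O)OC(C)(C)C`
F2 | step 7 | tert-butyl (Z)-2-(1-methoxyethenyl)but-2-enoate | `C/C=C(/C(=C)OC)C(=O)OC(C)(C)C`
F3 | step 7 | bromoketal of 8 carrying a tert-butoxycarbonyl group on C-3 | `C=C(C)[C@H]1CC(C)=C[C@H](O[C@@](CBr)(OC)/C(C(=O)OC(C)(C)C)=C/C)[C@@H]1OC(=O)/C(C)=C/C`
F4 | step 7 | 3-tert-butoxycarbonyl derivative of 14 (C-3 epimers) | `C=C(C)[C@H]1C[C@@]2(C)[C@@H]3C[C@](OC)(C(C(=O)OC(C)(C)C)[C@@H]2C)O[C@@H]3[C@@H]1OC(=O)/C(C)=C/C`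
F5 | step 2 | (S)-[5-(2-iodopropan-2-yl)-3-methylcyclohexa-1,3-dien-1-yl]oxy(trimethyl)silane | `CC1=CC(O[Si](C)(C)C)=C[C@H](C1)C(C)(C)I`
F6 | step 9 | 9α-O-{2-[bis(2,2,2-trifluoroethoxy)phosphoryl]propanoyl} derivative of 15 | `C=C(C)[C@H]1C[C@@]2(C)[C@H](CC(=O)C[C@@H]2C)[C@H](OC(=O)C(C)P(=O)(OCC(F)(F)F)OCC(F)(F)F)[C@@H]1OC(=O)/C(C)=C/C`
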